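The ten-membered lactone is disconnected at C3–C4, which lies between a latent C2 carbonyl and the Z C5=C6 olefin: a γ,δ-unsaturated α-keto ester, the retron of a Claisen rearrangement. The key step is a thermal [3,3] shift of an eight-membered 3-methylene-5-vinyl-1,4-dioxocan-2-one, in which the lactone atoms C1, O, C9, C8 and C7 bridge a temporary C6–O–C2 enol ether. In one operation the C3–C4 bond forms, the C6–O bond breaks, the ring grows from eight to ten atoms, the Z olefin is set by the bridge and the C2 ketone is unveiled for reagent-controlled reduction and acylation with sorbic acid.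

Key step: step 10

Remark: locants C1 to C12 are those of the seco acid of the target (C1 lactone carbonyl, C2 carbinol carrying the dienoate, C5=C6 ring olefin, C9 ring carbinol carrying the propyl group); the SMILES corresponds to the (2S,5Z,7S,8R,9R) isomer.

Step 1
Reactants: 1 butanal; 2 allyl 4-methoxyphenyl ether
Product: 4 (3S,4S)-3-(4-methoxyphenoxy)hept-1-en-4-ol, via allylborane 3 (not isolated)
Conditions: 2, s-BuLi, THF, −78 °C; (+)-Ipc2BOMe; BF3·OEt2; 1, −78 °C; then NaOH, H2O2, 0 °C to rt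
Reagents that add atoms: none
Why: Brown γ-alkoxyallylboration: the (Z)-γ-aryloxyallylborane 3 adds through a closed chair transition state, so its Z geometry gives the syn C8/C9 pair and the isopinocampheyl groups from (−)-α-pinene select the aldehyde face that gives the (3S,4S) enantiomer.

Step 2
Reactants: 4 (3S,4S)-3-(4-methoxyphenoxy)hept-1-en-4-ol; 5 2-(diethoxyphosphoryl)acetic acid
Product: 6 (3S,4R)-3-(4-methoxyphenoxy)hept-1-en-4-yl 2-(diethoxyphosphoryl)acetate
Conditions: PPh3, DIAD, toluene, 0 °C to rt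
Reagents that add atoms: none
Why: Mitsunobu esterification: SN2 attack of the acidic phosphonoacetate on the oxyphosphonium ion inverts C9, turning the syn pair of 4 into the anti C8/C9 relationship of the target while installing C1, C2 and the phosphonate needed in step 9.

Step 3
Reactants: 6 (3S,4R)-3-(4-methoxyphenoxy)hept-1-en-4-yl 2-(diethoxyphosphoryl)acetate
Product: 8 (2R,3R)-2-(4-methoxyphenoxy)-1-oxohexan-3-yl 2-(diethoxyphosphoryl)acetate, via diol 7 (not isolated)
Conditions: OsO4 (cat.), NaIO4, 2,6-lutidine, dioxane/H2O, rt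
Reagents that add atoms: osmium tetroxide O=[Os](=O)(=O)=O (source of the aldehyde oxygen), turned over by sodium periodate [Na+].[O-]I(=O)(=O)=O
Why: Lemieux–Johnson oxidative cleavage: the terminal vinyl group is dihydroxylated to diol 7 and cleaved in situ to the C7 aldehyde, the lutidine buffer protecting the α-aryloxy stereocentre and the β-acyloxy group from enolisation and elimination.

Step 4
Reactants: 8 (2R,3R)-2-(4-methoxyphenoxy)-1-oxohexan-3-yl 2-(diethoxyphosphoryl)acetate; 9 allyl methoxymethyl ether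
Product: 11 (3R,4S,5S,6R)-4-hydroxy-3-(methoxymethoxy)-5-(4-methoxyphenoxy)non-1-en-6-yl 2-(diethoxyphosphoryl)acetate, via allylborane 10 (not isolated)
Conditions: 9, s-BuLi, THF, −78 °C; (−)-Ipc2BOMe; BF3·OEt2; 8, −78 °C; then pH 7 buffer, H2O2, MeOH, 0 °C
Reagents that add atoms: none
Why: Second Brown γ-alkoxyallylboration: the closed chair transition state gives the syn C6/C7 pair and the isopinocampheyl groups from (+)-α-pinene deliver the allyl unit to the aldehyde face that makes C7 anti to C8, a sense that the Felkin–Anh preference of the α-aryloxy aldehyde reinforces.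

Step 5
Reactants: 11 (3R,4S,5S,6R)-4-hydroxy-3-(methoxymethoxy)-5-(4-methoxyphenoxy)non-1-en-6-yl 2-(diethoxyphosphoryl)acetate
Product: 12 (3R,4S,5R,6R)-4-acetoxy-3-(methoxymethoxy)-5-(4-methoxyphenoxy)non-1-en-6-yl 2-(diethoxyphosphoryl)acetate
Conditions: Ac2O, pyridine, DMAP (cat.), CH2Cl2, 0 °C
Reagents that add atoms: acetic anhydride CC(=O)OC(C)=O
Why: DMAP-catalysed acylation of the only free hydroxyl installs the C7 acetate of the target while every neighbouring oxygen is still capped, so no acyl migration is possible.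

Step 6
Reactants: 12 (3R,4S,5R,6R)-4-acetoxy-3-(methoxymethoxy)-5-(4-methoxyphenoxy)non-1-en-6-yl 2-(diethoxyphosphoryl)acetate
Product: 13 (3R,4S,5R,6R)-4-acetoxy-3-(methoxymethoxy)-5-(4-methoxyphenoxy)non-1-en-6-yl 2-diazo-2-(diethoxyphosphoryl)acetate
Conditions: p-ABSA, DBU, MeCN, 0 °C to rt
Reagents that add atoms: 4-acetamidobenzenesulfonyl azide CC(=O)Nc1ccc(cc1)S(=O)(=O)N=[N+]=[N-]
Why: Regitz diazo transfer to the doubly activated methylene of the phosphonoacetate, run while all hydroxyls are capped so that the amidine base cannot trigger acetyl migration.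

Step 7
Reactants: 13 (3R,4S,5R,6R)-4-acetoxy-3-(methoxymethoxy)-5-(4-methoxyphenoxy)non-1-en-6-yl 2-diazo-2-(diethoxyphosphoryl)acetate
Product: 14 (3R,4S,5R,6R)-4-acetoxy-3-hydroxy-5-(4-methoxyphenoxy)non-1-en-6-yl 2-diazo-2-(diethoxyphosphoryl)acetate
Conditions: Me2BBr, CH2Cl2, −78 °C; then sat. NaHCO3/THF
Reagents that add atoms: none
Why: Lewis acid cleavage of the methoxymethyl acetal by the bromoborane (O-boryl ether and bromomethyl methyl ether, hydrolysed on work-up) frees the C6 hydroxyl, while the acceptor-substituted diazo group, the aryl ether and the acetate should not react at −78 °C.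

Step 8
Reactants: 14 (3R,4S,5R,6R)-4-acetoxy-3-hydroxy-5-(4-methoxyphenoxy)non-1-en-6-yl 2-diazo-2-(diethoxyphosphoryl)acetate
Product: 15 diethyl [(5R,6S,7R,8R)-6-acetoxy-7-(4-methoxyphenoxy)-2-oxo-8-propyl-5-vinyl-1,4-dioxocan-3-yl]phosphonate (both C3 epimers)
Conditions: Rh2(OAc)4 (cat.), benzene, 80 °C, slow addition, high dilution
Reagents that add atoms: none
Why: Rhodium carbenoid O–H insertion: loss of N2 gives an electrophilic carbenoid that the C6 hydroxyl traps (oxonium ylide, then proton shift), closing the eight-membered 1,4-dioxocan-2-one and creating the temporary C6–O–C2 ether, with slow addition disfavouring oligomers and the new phosphonate-bearing centre forming as a mixture that step 9 erases.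

Step 9
Reactants: 15 diethyl [(5R,6S,7R,8R)-6-acetoxy-7-(4-methoxyphenoxy)-2-oxo-8-propyl-5-vinyl-1,4-dioxocan-3-yl]phosphonate
Product: 16 (5R,6S,7R,8R)-7-(4-methoxyphenoxy)-3-methylidene-2-oxo-8-propyl-5-vinyl-1,4-dioxocan-6-yl acetate
Conditions: LiN(SiMe3)2, THF, −78 °C; CH2O (g); −78 to 0 °C
Reagents that add atoms: formaldehyde C=O
Why: Horner–Wadsworth–Emmons olefination: the phosphonate carbanion, formed in preference to an acetate enolate because its C–H is far more acidic, adds to monomeric formaldehyde and expels diethyl phosphate to give the exocyclic enol ether that supplies C3.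

Step 10
Reactants: 16 (5R,6S,7R,8R)-7-(4-methoxyphenoxy)-3-methylidene-2-oxo-8-propyl-5-vinyl-1,4-dioxocan-6-yl acetate
Product: 17 (5Z,7S,8R,9R)-7-acetoxy-8-(4-methoxyphenoxy)-2-oxododec-5-en-9-olide
Conditions: toluene, 110 °C, sealed tube
Reagents that add atoms: none
Why: Claisen rearrangement ([3,3] sigmatropic shift) of the allyl vinyl ether C3=C2–O–C6–C5=C4 embedded in 16: the C3–C4 σ bond forms suprafacially through a six-membered chair-like array while the temporary C6–O bond breaks and the ether oxygen becomes the C2 ketone. The closest known reaction types are the rearrangement of 2-alkoxycarbonyl allyl vinyl ethers (enolpyruvyl ethers) to γ,δ-unsaturated α-keto esters and the Claisen ring expansion of vinyl-substituted cyclic enol ethers to medium rings. The ten-membered ring closes by a two-atom enlargement of the eight-membered ring, the bridge C7–C8–C9–O–C1 spanning positions 2 and 4 of the pericyclic array, so no end-to-end cyclisation of an open chain is needed. No stereocentre is created: the C6 stereocentre is destroyed and its information passes into the geometry of the C5=C6 olefin. The step needs Z selectivity, which the bridge should secure, because it can reach from C6 back to C1 only when C7 sits pseudo-axial on the chair (cis to C4), whereas the E pathway would need a near-antiperiplanar C2–O–C6–C7 torsion that the eight-membered ring cannot easily adopt. The acetate, aryl ether and lactone are inert to the neutral thermal conditions, and the 2-alkoxycarbonyl group lowers the barrier enough that about 110 °C should suffice.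

Step 11
Reactants: 17 (5Z,7S,8R,9R)-7-acetoxy-8-(4-methoxyphenoxy)-2-oxododec-5-en-9-olide
Product: 18 (2S,5Z,7S,8R,9R)-7-acetoxy-2-hydroxy-8-(4-methoxyphenoxy)dodec-5-en-9-olide
Conditions: RuCl[(S,S)-TsDPEN](p-cymene) (cat.), HCO2H/Et3N, CH2Cl2, 0 °C to rt
Reagents that add atoms: none
Why: Noyori-type asymmetric transfer hydrogenation of the α-keto lactone: by analogy with aryl ketones, where the sp2 substituent (here the lactone carbonyl) lies next to the arene ligand, the (S,S) ligand is expected to deliver hydride to the Re face of C2 and set the (2S) carbinol under reagent control, leaving olefin and esters untouched.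

Step 12
Reactants: 18 (2S,5Z,7S,8R,9R)-7-acetoxy-2-hydroxy-8-(4-methoxyphenoxy)dodec-5-en-9-olide; 19 sorbic acid
Product: 20 (2S,5Z,7S,8R,9R)-7-acetoxy-2-[(2E,4E)-hexa-2,4-dienoyloxy]-8-(4-methoxyphenoxy)dodec-5-en-9-olide
Conditions: 19, EDC·HCl, DMAP (cat.), CH2Cl2, 0 °C to rt
Reagents that add atoms: none
Why: Steglich esterification: carbodiimide activation of sorbic acid with catalytic DMAP acylates the only free hydroxyl with retention at C2.

Step 13
Reactants: 20 (2S,5Z,7S,8R,9R)-7-acetoxy-2-[(2E,4E)-hexa-2,4-dienoyloxy]-8-(4-methoxyphenoxy)dodec-5-en-9-olide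
Product: 21 (2S,5Z,7S,8R,9R)-7-acetoxy-2-[(2E,4E)-hexa-2,4-dienoyloxy]-8-hydroxydodec-5-en-9-olide (target)
Conditions: (NH4)2Ce(NO3)6, MeCN/H2O, 0 °C
Reagents that add atoms: none
Why: Oxidative removal of the 4-methoxyphenyl ether: two-electron oxidation of the electron-rich arene by tetravalent cerium gives a quinone oxocarbenium ion that water hydrolyses to benzoquinone and the free C8 hydroxyl, under brief acidic conditions that should neither promote 1,2-acetyl migration nor touch the electron-poor dienoate.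

Compound list
1 | butanal | CCCC=O | starting material
2 | allyl 4-methoxyphenyl ether (1-methoxy-4-(prop-2-en-1-yloxy)benzene) | C=CCOc1ccc(OC)cc1 | starting material
3 | [(Z)-3-(4-methoxyphenoxy)prop-2-en-1-yl]bis(isopinocampheyl)borane, isopinocampheyl groups from (−)-α-pinene | COc1ccc(O/C=C\CB([C@H]2C[C@H]3C[C@@H]([C@@H]2C)C3(C)C)[C@H]2C[C@H]3C[C@@H]([C@@H]2C)C3(C)C)cc1 | intermediate
4 | (3S,4S)-3-(4-methoxyphenoxy)hept-1-en-4-ol | C=C[C@H](Oc1ccc(OC)cc1)[C@H](CCC)O | intermediate
5 | 2-(diethoxyphosphoryl)acetic acid | OC(=O)CP(=O)(OCC)OCC | starting material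
6 | (3S,4R)-3-(4-methoxyphenoxy)hept-1-en-4-yl 2-(diethoxyphosphoryl)acetate | C=C[C@H](Oc1ccc(OC)cc1)[C@@H](CCC)OC(=O)CP(=O)(OCC)OCC | intermediate
7 | (3S,4R)-1,2-dihydroxy-3-(4-methoxyphenoxy)heptan-4-yl 2-(diethoxyphosphoryl)acetate (both C2 epimers) | OCC(O)[C@H](Oc1ccc(OC)cc1)[C@@H](CCC)OC(=O)CP(=O)(OCC)OCC | intermediate
8 | (2R,3R)-2-(4-methoxyphenoxy)-1-oxohexan-3-yl 2-(diethoxyphosphoryl)acetate | O=C[C@H](Oc1ccc(OC)cc1)[C@@H](CCC)OC(=O)CP(=O)(OCC)OCC | intermediate
9 | allyl methoxymethyl ether (3-(methoxymethoxy)prop-1-ene) | C=CCOCOC | starting material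
10 | [(Z)-3-(methoxymethoxy)prop-2-en-1-yl]bis(isopinocampheyl)borane, isopinocampheyl groups from (+)-α-pinene | COCO/C=C\CB([C@@H]1C[C@@H]2C[C@H]([C@H]1C)C2(C)C)[C@@H]1C[C@@H]2C[C@H]([C@H]1C)C2(C)C | intermediate
11 | (3R,4S,5S,6R)-4-hydroxy-3-(methoxymethoxy)-5-(4-methoxyphenoxy)non-1-en-6-yl 2-(diethoxyphosphoryl)acetate | C=C[C@@H](OCOC)[C@H](O)[C@H](Oc1ccc(OC)cc1)[C@@H](CCC)OC(=O)CP(=O)(OCC)OCC | intermediate
12 | (3R,4S,5R,6R)-4-acetoxy-3-(methoxymethoxy)-5-(4-methoxyphenoxy)non-1-en-6-yl 2-(diethoxyphosphoryl)acetate | C=C[C@@H](OCOC)[C@H](OC(C)=O)[C@H](Oc1ccc(OC)cc1)[C@@H](CCC)OC(=O)CP(=O)(OCC)OCC | intermediate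
13 | (3R,4S,5R,6R)-4-acetoxy-3-(methoxymethoxy)-5-(4-methoxyphenoxy)non-1-en-6-yl 2-diazo-2-(diethoxyphosphoryl)acetate | C=C[C@@H](OCOC)[C@H](OC(C)=O)[C@H](Oc1ccc(OC)cc1)[C@@H](CCC)OC(=O)C(=[N+]=[N-])P(=O)(OCC)OCC | intermediate
14 | (3R,4S,5R,6R)-4-acetoxy-3-hydroxy-5-(4-methoxyphenoxy)non-1-en-6-yl 2-diazo-2-(diethoxyphosphoryl)acetate | C=C[C@@H](O)[C@H](OC(C)=O)[C@H](Oc1ccc(OC)cc1)[C@@H](CCC)OC(=O)C(=[N+]=[N-])P(=O)(OCC)OCC | intermediate
15 | diethyl [(5R,6S,7R,8R)-6-acetoxy-7-(4-methoxyphenoxy)-2-oxo-8-propyl-5-vinyl-1,4-dioxocan-3-yl]phosphonate (both C3 epimers) | CCOP(=O)(OCC)C1O[C@H](C=C)[C@H](OC(C)=O)[C@H](Oc2ccc(OC)cc2)[C@@H](CCC)OC1=O | intermediate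
16 | (5R,6S,7R,8R)-7-(4-methoxyphenoxy)-3-methylidene-2-oxo-8-propyl-5-vinyl-1,4-dioxocan-6-yl acetate | C=C1O[C@H](C=C)[C@H](OC(C)=O)[C@H](Oc2ccc(OC)cc2)[C@@H](CCC)OC1=O | intermediate
17 | (5Z,7S,8R,9R)-7-acetoxy-8-(4-methoxyphenoxy)-2-oxododec-5-en-9-olide | O=C1CC/C=C\[C@H](OC(C)=O)[C@H](Oc2ccc(OC)cc2)[C@@H](CCC)OC1=O | intermediate
18 | (2S,5Z,7S,8R,9R)-7-acetoxy-2-hydroxy-8-(4-methoxyphenoxy)dodec-5-en-9-olide | O[C@H]1CC/C=C\[C@H](OC(C)=O)[C@H](Oc2ccc(OC)cc2)[C@@H](CCC)OC1=O | intermediate
19 | sorbic acid ((2E,4E)-hexa-2,4-dienoic acid) | C/C=C/C=C/C(=O)O | starting material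
20 | (2S,5Z,7S,8R,9R)-7-acetoxy-2-[(2E,4E)-hexa-2,4-dienoyloxy]-8-(4-methoxyphenoxy)dodec-5-en-9-olide | C/C=C/C=C/C(=O)O[C@H]1CC/C=C\[C@H](OC(C)=O)[C@H](Oc2ccc(OC)cc2)[C@@H](CCC)OC1=O | intermediate
21 | (2S,5Z,7S,8R,9R)-7-acetoxy-2-[(2E,4E)-hexa-2,4-dienoyloxy]-8-hydroxydodec-5-en-9-olide | C/C=C/C=C/C(=O)O[C@H]1CC/C=C\[C@H](OC(C)=O)[C@H](O)[C@@H](CCC)OC1=O | target

Total step count: 13 steps.
Longest linear sequence: 13 steps (1 to 21); compounds 2, 5, 9 and 19 are commercial and enter directly.

Steps most likely to fail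

Step 10 (key step). The rearrangement may leak through the transition state with C7 pseudo-equatorial, or the enol ether may decompose before it rearranges, so that the E ring olefin contaminates 17. The fallback sets out from 16 and sets the geometry under thermodynamic control in a separate operation. The crude Claisen product, containing the (5E)-configured keto lactone F1, is not separated but equilibrated by reversible thiyl radical addition (PhSSPh cat., hν, benzene, rt). This should funnel the mixture to the Z isomer, which is expected to be the more stable one in a ten-membered ring, and so returns to 17.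

Step 8. The carbenoid may be consumed by 1,5 C–H insertion into the C8–H or propyl C–H bonds (γ-lactone formation) or by intermolecular O–H insertion (oligomers) faster than it closes the eight-membered ring. The fallback reverses the order of bond formation: the ether is made intermolecularly and the ring is closed through the ester bond.

It sets out from 4, which is silylated (TBSCl, imidazole) to the silyl ether F2. F2 is cleaved as in step 3 to the aldehyde F3, which is allylborated as in step 4 to the homoallylic alcohol F4. F4 is acetylated to the acetate F5, and the acetal is cleaved with Me2BBr to the C6 alcohol F6.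

Intermolecular Rh2(OAc)4-catalysed O–H insertion of tert-butyl 2-diazo-2-(diethoxyphosphoryl)acetate into F6 gives the phosphonate ether F7. Olefination with formaldehyde as in step 9 gives the enolpyruvyl ether F8, and aqueous trifluoroacetic acid removes the tert-butyl ester and the silyl ether to give the seco acid F9. Mitsunobu macrolactonisation (PPh3, DIAD, toluene, high dilution) closes the eight-membered lactone with the same inversion at C9 that step 2 provides, and so returns to 16.

Step 7. The Lewis acid may destroy the diazo group, or the acetate may migrate to the freed C6 hydroxyl during acetal cleavage. The fallback moves the acetal cleavage ahead of the diazo transfer and carries C6 through the basic step as a silyl ether. It sets out from 12, which is treated with Me2BBr at −78 °C to give the alcohol F10. F10 is silylated (Et3SiOTf, 2,6-lutidine, −78 °C) to the triethylsilyl ether F11, which undergoes diazo transfer as in step 6 to the diazo ester F12. Desilylation with HF·pyridine, acidic conditions that do not move the acetate, returns to 14.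

Further compounds
F1 | step 10 | (5E,7S,8R,9R)-7-acetoxy-8-(4-methoxyphenoxy)-2-oxododec-5-en-9-olide | O=C1CC/C=C/[C@H](OC(C)=O)[C@H](Oc2ccc(OC)cc2)[C@@H](CCC)OC1=O
F2 | step 8 | tert-butyl{[(3S,4S)-3-(4-methoxyphenoxy)hept-1-en-4-yl]oxy}dimethylsilane | C=C[C@H](Oc1ccc(OC)cc1)[C@H](CCC)O[Si](C)(C)C(C)(C)C
F3 | step 8 | 3-[tert-butyl(dimethyl)silyl]oxy-2-(4-methoxyphenoxy)hexanal, configuration as in F2 | O=C[C@H](Oc1ccc(OC)cc1)[C@H](CCC)O[Si](C)(C)C(C)(C)C
F4 | step 8 | 6-[tert-butyl(dimethyl)silyl]oxy-3-(methoxymethoxy)-5-(4-methoxyphenoxy)non-1-en-4-ol, C3 to C5 configured as in 11 and C6 as in 4 | C=C[C@@H](OCOC)[C@H](O)[C@H](Oc1ccc(OC)cc1)[C@H](CCC)O[Si](C)(C)C(C)(C)C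
F5 | step 8 | C4 acetate of F4 | C=C[C@@H](OCOC)[C@H](OC(C)=O)[C@H](Oc1ccc(OC)cc1)[C@H](CCC)O[Si](C)(C)C(C)(C)C
F6 | step 8 | 6-[tert-butyl(dimethyl)silyl]oxy-3-hydroxy-5-(4-methoxyphenoxy)non-1-en-4-yl acetate, configuration as in F5 | C=C[C@@H](O)[C@H](OC(C)=O)[C@H](Oc1ccc(OC)cc1)[C@H](CCC)O[Si](C)(C)C(C)(C)C
F7 | step 8 | tert-butyl 2-(diethoxyphosphoryl)-2-(nonenyloxy)acetate formed from F6 at its C3 oxygen (both epimers at the phosphonate carbon) | C=C[C@@H](OC(C(=O)OC(C)(C)C)P(=O)(OCC)OCC)[C@H](OC(C)=O)[C@H](Oc1ccc(OC)cc1)[C@H](CCC)O[Si](C)(C)C(C)(C)C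
F8 | step 8 | tert-butyl 2-(nonenyloxy)acrylate derived from F7 | C=C[C@@H](OC(=C)C(=O)OC(C)(C)C)[C@H](OC(C)=O)[C@H](Oc1ccc(OC)cc1)[C@H](CCC)O[Si](C)(C)C(C)(C)C
F9 | step 8 | 2-{[4-acetoxy-6-hydroxy-5-(4-methoxyphenoxy)non-1-en-3-yl]oxy}acrylic acid, configuration as in F6 | C=C[C@@H](OC(=C)C(=O)O)[C@H](OC(C)=O)[C@H](Oc1ccc(OC)cc1)[C@H](CCC)O
F10 | step 7 | (3R,4S,5R,6R)-4-acetoxy-3-hydroxy-5-(4-methoxyphenoxy)non-1-en-6-yl 2-(diethoxyphosphoryl)acetate | C=C[C@@H](O)[C@H](OC(C)=O)[C@H](Oc1ccc(OC)cc1)[C@@H](CCC)OC(=O)CP(=O)(OCC)OCC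
F11 | step 7 | C3 triethylsilyl ether of F10 | C=C[C@@H](O[Si](CC)(CC)CC)[C@H](OC(C)=O)[C@H](Oc1ccc(OC)cc1)[C@@H](CCC)OC(=O)CP(=O)(OCC)OCC
F12 | step 7 | C3 triethylsilyl ether of 14 | C=C[C@@H](O[Si](CC)(CC)CC)[C@H](OC(C)=O)[C@H](Oc1ccc(OC)cc1)[C@@H](CCC)OC(=O)C(=[N+]=[N-])P(=O)(OCC)OCC
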